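**Plan**
Rings: A is the tetrasubstituted ring (C1 OH, C2 benzyl, C3 OMe, C5 CH2CH2), B is 3-methoxyphenyl and C is 4-hydroxyphenyl.
Cuts: the diarylmethane CH2 is traced back to C=O. Both bonds of that carbon (A-C2–C and C-C4'–C) are then cut together, which leaves CO2. Last, the A-C5–CH2 bond of the ethano bridge is cut.
Enabling feature: the CH2 sits between two carbons that each form a carbanion easily. A-C2 is the only ring C–H flanked by two oxygen-bearing carbons (C1–O and C3–OMe). C-C4' is para to the phenol oxygen and is reached from a para-bromide, so an electrophilic C1 unit can join two aryl anions.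
Forward: no ring is built. B is joined to A by hydroboration and B-alkyl Suzuki coupling, C and A are then joined through CO2 as a diaryl ketone, and the route ends with MOM removal and C=O → CH2.
Stereochemistry: the target has none, so there is nothing to set or protect.

Key step: step 4

Remark: the target SMILES has no stereocentre, stereoaxis or stereogenic double bond. The "single enantiomer" is therefore the one achiral compound, and the only stereocentre on the route (in transient 15) is erased in the same flask.

**Step 1**
Reactants: 1 3-bromo-5-methoxyphenol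
Product: 2 1-bromo-3-methoxy-5-(methoxymethoxy)benzene
Conditions: MOMCl, i-Pr2NEt, CH2Cl2, 0 °C → rt
Reagents that add atoms: chloromethyl methyl ether (MOMCl), COCCl
Why: O-alkylation of a phenol with a reactive α-chloro ether (MOM protection) is routine, and the acetal oxygen later acts as the stronger of the two ortho-directing groups.

**Step 2**
Reactants: 3 3-vinylanisole (1-ethenyl-3-methoxybenzene); 2 1-bromo-3-methoxy-5-(methoxymethoxy)benzene
Product: 5 1-methoxy-3-(methoxymethoxy)-5-[2-(3-methoxyphenyl)ethyl]benzene, via B-[2-(3-methoxyphenyl)ethyl]-9-borabicyclo[3.3.1]nonane 4 (not isolated)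
Conditions: 3, 9-BBN (0.5 M), THF, 0 °C → rt; then 2, PdCl2(dppf) (3 mol %), 3 M aq NaOH, THF, 65 °C
Reagents that add atoms: none
Why: 9-BBN places boron on the terminal carbon of the styrene (anti-Markovnikov hydroboration), and the primary B-alkyl-9-BBN should couple with the aryl bromide under B-alkyl Suzuki–Miyaura conditions, in which dppf holds back β-hydride elimination and the MOM and OMe groups are inert to aqueous base.

**Step 3**
Reactants: 6 4-bromophenol
Product: 7 1-bromo-4-(methoxymethoxy)benzene
Conditions: MOMCl, i-Pr2NEt, CH2Cl2, 0 °C → rt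
Reagents that add atoms: chloromethyl methyl ether (MOMCl), COCCl
Why: the same MOM protection removes the acidic OH, so the bromide can undergo clean halogen–lithium exchange.

**Step 4**
Reactants: 7 1-bromo-4-(methoxymethoxy)benzene; 8 carbon dioxide; 5 1-methoxy-3-(methoxymethoxy)-5-[2-(3-methoxyphenyl)ethyl]benzene
Product: 13 {2-methoxy-6-(methoxymethoxy)-4-[2-(3-methoxyphenyl)ethyl]phenyl}[4-(methoxymethoxy)phenyl]methanone, via 4-(methoxymethoxy)phenyllithium 9 (not isolated), via lithium 4-(methoxymethoxy)benzoate 10 (not isolated), via ring-A aryllithium 11 (not isolated), via dilithium gem-diolate 12 (not isolated)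
Conditions: (a) 7, n-BuLi (0.98 equiv), THF, −78 °C; dry CO2 gas, −78 °C → rt; evaporate to dryness under vacuum (removes CO2 and n-BuBr), Ar, fresh THF; (b) 5, n-BuLi (1.0 equiv), THF, 0 °C → rt; (c) cannulate (b) into (a) (1.5 equiv of 10), 0 → 40 °C; pour into ice-water
Reagents that add atoms: carbon dioxide (compound 8), O=C=O
Why: Bromine–lithium exchange converts 7 into 9, which adds to CO2 to give carboxylate 10, and once all free CO2 has been stripped the carbanion 11, made by directed ortho-metalation of 5, attacks the carboxylate carbon to give gem-diolate 12. Since 12 cannot expel lithium oxide it survives until the inverse aqueous quench, so ketone 13 is released only after every organolithium has been destroyed and no triarylcarbinol can form. The closest known reaction type is the ketone synthesis from a lithium carboxylate and an organolithium, including its one-pot form in which the carboxylate is first made from CO2 and another organolithium. No ring is closed and no stereocentre is created. The step needs site-selective deprotonation of 5 at A-C2, which the cooperative chelating OMOM and OMe neighbours secure (5-alkylresorcinol diethers lithiate there with n-BuLi in THF), whereas ring B offers only sites next to a single OMe and the benzylic CH2 groups are kinetically inert without TMEDA. The crowded 2,6-dioxygenated carbon is given the nucleophile role and the unhindered para-substituted benzoate the electrophile role, and 11, being the more stabilised aryllithium, should neither metalate 10 next to its OMOM group nor exchange with leftover 7.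

**Step 5**
Reactants: 13 {2-methoxy-6-(methoxymethoxy)-4-[2-(3-methoxyphenyl)ethyl]phenyl}[4-(methoxymethoxy)phenyl]methanone
Product: 14 (4-hydroxyphenyl){2-hydroxy-6-methoxy-4-[2-(3-methoxyphenyl)ethyl]phenyl}methanone
Conditions: conc. HCl (cat.), MeOH, 50 °C
Reagents that add atoms: none
Why: acid-catalysed acetal exchange (MOM cleavage) passes the CH2 unit to methanol and leaves the aryl methyl ethers and the ketone untouched, and at the ketone stage rings A and C are still deactivated against alkylation by the released C1 electrophile.

**Step 6**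
Reactants: 14 (4-hydroxyphenyl){2-hydroxy-6-methoxy-4-[2-(3-methoxyphenyl)ethyl]phenyl}methanone
Product: 16 2-(4-hydroxybenzyl)-3-methoxy-5-[2-(3-methoxyphenyl)ethyl]phenol (IN0509), via benzhydrol 15 (not isolated)
Conditions: Et3SiH (4 equiv), TFA–CH2Cl2 (1:1), 0 °C → rt
Reagents that add atoms: none
Why: in this ionic hydrogenation (Kursanov–Parnes reduction) the protonated ketone takes a hydride from the silane to give carbinol 15, which ionises at once to a benzhydryl cation stabilised by the o-OH/o-OMe ring A and the p-hydroxyphenyl ring C and accepts a second hydride, while the phenols, the methyl ethers and the ethano bridge are inert.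

**Compound list**
1 | 3-bromo-5-methoxyphenol | COc1cc(O)cc(Br)c1 | starting material
2 | 1-bromo-3-methoxy-5-(methoxymethoxy)benzene | COCOc1cc(Br)cc(OC)c1 | intermediate
3 | 3-vinylanisole | COc1cccc(C=C)c1 | starting material
4 | B-[2-(3-methoxyphenyl)ethyl]-9-borabicyclo[3.3.1]nonane | COc1cccc(CCB2C3CCCC2CCC3)c1 | intermediate
5 | 1-methoxy-3-(methoxymethoxy)-5-[2-(3-methoxyphenyl)ethyl]benzene | COCOc1cc(CCc2cccc(OC)c2)cc(OC)c1 | intermediate
6 | 4-bromophenol | Oc1ccc(Br)cc1 | starting material
7 | 1-bromo-4-(methoxymethoxy)benzene | COCOc1ccc(Br)cc1 | intermediate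
8 | carbon dioxide | O=C=O | starting material
9 | 4-(methoxymethoxy)phenyllithium | [Li]c1ccc(OCOC)cc1 | intermediate
10 | lithium 4-(methoxymethoxy)benzoate | [Li+].[O-]C(=O)c1ccc(OCOC)cc1 | intermediate
11 | {2-methoxy-6-(methoxymethoxy)-4-[2-(3-methoxyphenyl)ethyl]phenyl}lithium | [Li]c1c(OC)cc(CCc2cccc(OC)c2)cc1OCOC | intermediate
12 | dilithium {2-methoxy-6-(methoxymethoxy)-4-[2-(3-methoxyphenyl)ethyl]phenyl}[4-(methoxymethoxy)phenyl]methanediolate | [Li+].[Li+].[O-]C([O-])(c1ccc(OCOC)cc1)c1c(OC)cc(CCc2cccc(OC)c2)cc1OCOC | intermediate
13 | {2-methoxy-6-(methoxymethoxy)-4-[2-(3-methoxyphenyl)ethyl]phenyl}[4-(methoxymethoxy)phenyl]methanone | COCOc1ccc(C(=O)c2c(OC)cc(CCc3cccc(OC)c3)cc2OCOC)cc1 | intermediate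
14 | (4-hydroxyphenyl){2-hydroxy-6-methoxy-4-[2-(3-methoxyphenyl)ethyl]phenyl}methanone | COc1cccc(CCc2cc(O)c(C(=O)c3ccc(O)cc3)c(OC)c2)c1 | intermediate
15 | 2-[hydroxy(4-hydroxyphenyl)methyl]-3-methoxy-5-[2-(3-methoxyphenyl)ethyl]phenol (racemic, transient) | COc1cccc(CCc2cc(O)c(C(O)c3ccc(O)cc3)c(OC)c2)c1 | intermediate
16 | 2-(4-hydroxybenzyl)-3-methoxy-5-[2-(3-methoxyphenyl)ethyl]phenol (IN0509, achiral) | COc1cccc(CCc2cc(O)c(Cc3ccc(O)cc3)c(OC)c2)c1 | target

**Step count**
Total steps: 6. Longest linear sequence: 5 (steps 1, 2, 4, 5, 6). Step 3 is a one-step side branch.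

**Steps most likely to fail**

Step 4. The crowded aryllithium may add only slowly to the sparingly soluble carboxylate salt. It would then be lost gradually to proton abstraction from the medium or to traces of CO2 that were not removed. The fallback sets out from 10 (made from 7 and 8 as in step 4) and from 11, and it returns at 13.
- Salt 10 is acidified with cold dilute HCl to pH 4 to give 4-(methoxymethoxy)benzoic acid F1.
- This acid is coupled with MeNH(OMe)·HCl (EDC·HCl, i-Pr2NEt, CH2Cl2) to give N-methoxy-4-(methoxymethoxy)-N-methylbenzamide F2.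
- Aryllithium 11 adds to this soluble, neutral and much more electrophilic acyl donor at −78 → 0 °C in THF to give the chelated lithium hemiaminal alkoxide F3.
- That adduct collapses to 13 only on aqueous quench (Weinreb ketone synthesis).

The carbonyl carbon still comes from CO2 and the same two aryl–carbon bonds are formed, but in separate operations.

Step 6. The first hydride transfer to the strongly stabilised, hindered protonated ketone may be sluggish. Prolonged contact with TFA could then cleave an aryl–carbon bond, either by protodeacylation of ring A or by loss of the p-hydroxybenzyl unit from the product. The fallback sets out from 13, bypasses 14 and 15, and returns at 16.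
- LiAlH4 in THF (0 °C → rt) reduces the protected ketone to the racemic carbinol {2-methoxy-6-(methoxymethoxy)-4-[2-(3-methoxyphenyl)ethyl]phenyl}[4-(methoxymethoxy)phenyl]methanol F4.
- Its doubly benzylic C–O bond is cleaved by hydrogenolysis (H2, Pd/C, EtOH, trace AcOH) to give 1-methoxy-3-(methoxymethoxy)-2-[4-(methoxymethoxy)benzyl]-5-[2-(3-methoxyphenyl)ethyl]benzene F5.
- Catalytic HCl in MeOH, as in step 5, then frees both phenols.

No strong acid meets the ketone on this path.

Step 2. Slow transmetalation of the alkylborane may allow protodeboronation, or β-hydride elimination from the alkylpalladium species, to overtake the coupling. The fallback sets out from 2 and 3 and returns at 5.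
- A Heck reaction (Pd(OAc)2, P(o-tol)3, Et3N, DMF, 100 °C) joins the same two building blocks as 1-methoxy-3-(methoxymethoxy)-5-[(E)-2-(3-methoxyphenyl)ethenyl]benzene F6.
- Hydrogenation of the alkene (H2, Pd/C, EtOAc, rt) then leaves the MOM and OMe groups untouched.

**Further compounds**
F1 | step 4 | 4-(methoxymethoxy)benzoic acid | COCOc1ccc(C(=O)O)cc1
F2 | step 4 | N-methoxy-4-(methoxymethoxy)-N-methylbenzamide | COCOc1ccc(C(=O)N(C)OC)cc1
F3 | step 4 | lithium [methoxy(methyl)amino]{2-methoxy-6-(methoxymethoxy)-4-[2-(3-methoxyphenyl)ethyl]phenyl}[4-(methoxymethoxy)phenyl]methanolate (racemic) | [Li+].[O-]C(N(C)OC)(c1ccc(OCOC)cc1)c1c(OC)cc(CCc2cccc(OC)c2)cc1OCOC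
F4 | step 6 | {2-methoxy-6-(methoxymethoxy)-4-[2-(3-methoxyphenyl)ethyl]phenyl}[4-(methoxymethoxy)phenyl]methanol (racemic) | COCOc1ccc(C(O)c2c(OC)cc(CCc3cccc(OC)c3)cc2OCOC)cc1
F5 | step 6 | 1-methoxy-3-(methoxymethoxy)-2-[4-(methoxymethoxy)benzyl]-5-[2-(3-methoxyphenyl)ethyl]benzene | COCOc1ccc(Cc2c(OC)cc(CCc3cccc(OC)c3)cc2OCOC)cc1
F6 | step 2 | 1-methoxy-3-(methoxymethoxy)-5-[(E)-2-(3-methoxyphenyl)ethenyl]benzene | COCOc1cc(/C=C/c2cccc(OC)c2)cc(OC)c1
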